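**Conventions.** The core is numbered as a 3,7-dioxabicyclo[3.3.0]octane: bridgeheads C1 and C5, aryl-bearing carbons C2 and C6, ring oxygens O3 and O7, methylenes C4 and C8. Ring A is C1–C2–O3–C4–C5 and ring B is C5–C6–O7–C8–C1. Ar = 4-(benzyloxy)-3-methoxyphenyl; TBS = tert-butyldimethylsilyl. Compounds 1–15 are those of the steps and of the compound list.

## The problem

Compound 15 is a C2-symmetric 3,7-dioxabicyclo[3.3.0]octane in which rings A and B share the C1–C5 bond and are necessarily cis-fused. Both bridgeheads are tertiary alcohols, so two fully substituted carbinol carbons are directly bonded, and C2 and C6 each carry a 4-hydroxy-3-methoxyphenyl group on the exo face, cis to the hydroxyl of the neighbouring bridgehead. The four stereocentres, (1R,2S,5R,6S), reduce by symmetry to one benzylic centre and the bridgehead next to it. The benzylic centre is a secondary carbinol of a kind that catalysis sets reliably, and once in place it can direct the adjacent bridgehead by 1,2-induction; the reverse order would leave the benzylic centres to thermodynamic control alone. The C2–O3 and C6–O7 bonds are p-oxygenated benzylic ethers: acid ionises them (epimerisation, ring opening, pinacol-type shifts of the neighbouring tertiary diol), hydrogen on palladium can cleave them, and the free phenols do not tolerate oxidants or strong bases. The enabling feature is that C1 and C5 are neighbouring tertiary carbinols that each bear exactly one methylene (C8 on C1, C4 on C5), which is what a 1,2-diketone spanning C1–C5 becomes after one CH2 unit is added to each carbonyl. Because each methylene is bonded to the benzylic oxygen of the other half (O7–C8, O3–C4), spiro-oxiranes at C1 and C5 would supply both the bridgehead oxygen and an electrophilic carbon for ring closure.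

## Retrosynthesis

**15 from 14 (two O–benzyl bonds).** The phenols are masked as benzyl ethers in 14. Free phenols or phenoxides would quench the zinc and ylide reagents, be oxidised by permanganate and compete as nucleophiles in the ring closure; benzyl ethers survive every step. The forward step must be a hydrogenolysis mild enough to spare the ring benzylic ethers.

**14 from 11 (O3–C4 and O7–C8).** Both rings are opened at the oxygen–methylene bonds, giving the 2,2'-bioxirane 11 via the non-isolated intermediates 12 and 13. The neighbouring cut at the benzylic C2–O3 and C6–O7 bonds would require a benzylic cation, acid, and thermodynamic control of C2 and C6. The chosen cut asks only for SN2 at a primary carbon, which touches no stereocentre. The precursor 11 is acyclic apart from the oxiranes and still C2-symmetric. The forward reaction must favour 5-exo attack on the far oxirane over attack on the near one.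

**11 from 8 and 9 (C1–C8, C5–C4 and the two oxirane C–O bonds).** Removing both methylenes gives the 1,2-diketone 8 and trimethylsulfonium iodide 9. Cutting C1–C5 instead would need a reductive coupling that sets two adjacent quaternary centres without an identifiable control element. Adding oxygen to a preformed 2,3-dimethylidene unit is kept in reserve. The diketone has only two stereocentres, both benzylic and of the same origin. The forward step must deliver 1,2-induction at both carbonyls and avoid enolisation.

**8 from 7 (functional-group change).** The 1,2-dione is the oxidised form of the alkyne in 7. This turns the C1–C5 unit into a two-carbon linchpin to which both benzylic carbons can be joined by carbonyl addition. The oxidation must stop at the dione and leave the electron-rich arenes, benzyl ethers and silyl ethers intact.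

**7 from 5 and 1, via 6 (C5–C6).** The alkynyl–carbinol bond is cut to the terminal alkyne 5 and aldehyde 1, and the new carbinol of 6 is silylated. The neighbouring option is asymmetric reduction of the corresponding ynedione. Such aryl alkynyl ketones offer a transfer-hydrogenation catalyst like RuCl(p-cymene)(TsDPEN) two unsaturated flanks that are hard to distinguish, and they are strong Michael acceptors. Addition to the aldehyde sets the centre in the bond-forming event. The forward reaction must be reagent-controlled, since the existing centre is too remote to help or hinder.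

**5 from 1 and 2, via 3 and 4 (C1–C2).** The same alkynylation is applied to aldehyde 1 with trimethylsilylacetylene 2. The silyl cap prevents double addition, and after O-silylation of 3 to 4 it is removed by methanolysis. All skeletal carbons then come from 1 (twice), 2 and 9.

## Roads not taken

**Alternative 1:** The cut is at the two aryl–carbon bonds (C2–aryl, C6–aryl). In the forward sense BF3·OEt2 would ionise the tartrate-derived 1,5-O-isopropylidene bis-lactol diacetate A1 at both anomeric carbons, and the arylzinc reagent A2 would add to each oxocarbenium ion to give the acetonide A3. Acetonide removal and debenzylation would follow.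
- Merits: the bridgehead carbinols come from the chiral pool, so their absolute configuration is certain; the aryl groups enter last, which makes aryl variation easy; the exo-aryl isomer is the thermodynamically preferred one.
- Weak points: A1 must first be built by twofold C-hydroxymethylation of a β-alkoxy ester enolate (two adjacent quaternary carbons, ready β-elimination), then lactonisation, reduction and acetylation, so the hard part only moves to the core. With the acetonide in place the system is a propellane, each face of an oxocarbenium ion is flanked by a five-membered ring, and a bias toward the face syn to the bridgehead oxygen is not assured. The first-formed aryl ether is a p-alkoxybenzylic ether that BF3 can re-ionise. The final acetonide hydrolysis needs acid next to the same labile bonds.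
- Comparison: this road is better in absolute control at C1 and C5 and in late-stage flexibility. The chosen plan sets against it ring closures that never ionise a benzylic carbon, no double quaternisation of an enolate, and stereocentres that each have a named controller.

**Alternative 2:** The cut is the C1–C2 bond. Irradiation of the α-keto-γ-lactone A4 (ring B preformed, C5 bearing the hydroxyl and a CH2–O–CH2Ar arm) would excite the C1 ketone, which abstracts the benzylic hydrogen of the ether. The 1,5-biradical then closes to the hydroxy lactone A5, forming C1–C2, the C1 hydroxyl and ring A (Norrish–Yang cyclisation). Reduction of the C8 lactone carbonyl to a methylene and debenzylation would finish.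
- Merits: a C–C bond is made from a C–H bond without reagents; the C1 hydroxyl arrives unprotected; cis-fusion is enforced; the reaction type has precedent for hydroxylated furofuran skeletons.
- Weak points: A4 already holds C5 and C6 in defined configuration next to a vicinal dicarbonyl, so its enantioselective preparation is a synthesis of its own. The C2 configuration depends on biradical conformation. Back hydrogen transfer, fragmentation and electron transfer from the electron-rich arenes compete. The lactone must later be reduced to a cyclic ether, typically through a lactol and a Lewis-acid-mediated ionic reduction that endangers the benzylic ethers.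
- Comparison: this road is better in redox and atom economy at the C1–C2 bond, and it would allow two different aryl groups. The chosen plan sets against it the use of C2 symmetry (each operation serves both halves) and the absence of a late carbonyl removal.

**Alternative 3:** The cuts are C1–C2 and C5–C6 (aldol) and the two acyl C–O bonds. The lithium enolate of dimethyl L-tartrate acetonide A6 would add to aldehyde 1 at each α-carbon in turn, each aldolate lactonising onto the ester of the neighbouring carbon to give the bis-lactone A7. Both lactone carbonyls would then be reduced to methylenes and the acetonide and benzyl groups removed.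
- Merits: it is the shortest conceivable assembly of the skeleton, from two cheap materials; chirality comes from the chiral pool; the C1 and C5 oxygens are present from the start.
- Weak points: enolates of A6 are short-lived (β-elimination of the ring oxygen) and react cleanly only with very reactive electrophiles. The aldol with an electron-rich aryl aldehyde is reversible. The second enolisation must occur beside a new quaternary centre. The benzylic configuration rests on the simple diastereoselection of a fully substituted enolate with no clear control element. Two lactone carbonyls next to ionisable benzylic C–O bonds must then be taken down to CH2.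
- Comparison: if the double aldol worked, this road would be several steps shorter and need no asymmetric catalyst, a real advantage in step economy. The chosen plan sets against it that C4 and C8 arrive at the correct oxidation level and that no step rests on a fragile enolate.

Key step: step 7

Assumption: (R,R)-ProPhenol with Me2Zn is taken to deliver the alkynyl group to the Re face of an aryl aldehyde, by analogy with the facial sense of its alkynylations of other aldehydes; if the sense proves opposite, (S,S)-ProPhenol is used in steps 1 and 4 and nothing else changes.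

## Route

Step 1
Reactants: 1 4-(benzyloxy)-3-methoxybenzaldehyde; 2 trimethylsilylacetylene
Product: 3 (S)-1-[4-(benzyloxy)-3-methoxyphenyl]-3-(trimethylsilyl)prop-2-yn-1-ol
Conditions: 2 (3 equiv), Me2Zn (3 equiv), (R,R)-ProPhenol (10 mol %), Ph3P=O (20 mol %), toluene, 0–4 °C; aq. NH4Cl
Reagents that add atoms: none
Why: Zn–ProPhenol-catalysed asymmetric alkynylation of an aromatic aldehyde; the dinuclear zinc alkynylide transfers the alkynyl group to the Re face of 1 and so sets the future C2 as (S) under reagent control.

Step 2
Reactants: 3 (S)-1-[4-(benzyloxy)-3-methoxyphenyl]-3-(trimethylsilyl)prop-2-yn-1-ol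
Product: 4 (S)-tert-butyl({1-[4-(benzyloxy)-3-methoxyphenyl]-3-(trimethylsilyl)prop-2-yn-1-yl}oxy)dimethylsilane
Conditions: TBSCl, imidazole, DMF, 23 °C
Reagents that add atoms: tert-butyldimethylsilyl chloride, CC(C)(C)[Si](C)(C)Cl
Why: Standard silylation of a secondary alcohol; the bulky, poorly coordinating TBS group is chosen because it must later enforce non-chelated addition in step 7 and leave with fluoride in step 8.

Step 3
Reactants: 4 (S)-tert-butyl({1-[4-(benzyloxy)-3-methoxyphenyl]-3-(trimethylsilyl)prop-2-yn-1-yl}oxy)dimethylsilane
Product: 5 (R)-tert-butyl({1-[4-(benzyloxy)-3-methoxyphenyl]prop-2-yn-1-yl}oxy)dimethylsilane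
Conditions: K2CO3 (0.3 equiv), MeOH, 0 → 23 °C
Reagents that add atoms: none
Why: Base-catalysed methanolysis of the alkynyl C–Si bond; the secondary O–TBS ether and the benzyl ether are inert to catalytic methoxide and the propargylic C–H is not acidic enough to epimerise (the descriptor changes to R only because ethynyl ranks below the aryl group).

Step 4
Reactants: 5 (R)-tert-butyl({1-[4-(benzyloxy)-3-methoxyphenyl]prop-2-yn-1-yl}oxy)dimethylsilane; 1 4-(benzyloxy)-3-methoxybenzaldehyde
Product: 6 (1S,4S)-1,4-bis[4-(benzyloxy)-3-methoxyphenyl]-4-[(tert-butyldimethylsilyl)oxy]but-2-yn-1-ol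
Conditions: 5 (1.5 equiv, excess recovered), Me2Zn (2.5 equiv), (R,R)-ProPhenol (10 mol %), Ph3P=O (20 mol %), toluene, 0–4 °C; aq. NH4Cl
Reagents that add atoms: none
Why: Second Zn–ProPhenol alkynylation with the same Re-face delivery, which sets the future C6 as (S); the existing centre lies four atoms away across the linear alkyne, so reagent control alone decides, and minor-enantiomer material from step 1 ends mainly in the unlike diastereomer, which can be removed by chromatography here or after step 5.

Step 5
Reactants: 6 (1S,4S)-1,4-bis[4-(benzyloxy)-3-methoxyphenyl]-4-[(tert-butyldimethylsilyl)oxy]but-2-yn-1-ol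
Product: 7 (1S,4S)-1,4-bis[4-(benzyloxy)-3-methoxyphenyl]-1,4-bis[(tert-butyldimethylsilyl)oxy]but-2-yne
Conditions: TBSCl, imidazole, DMF, 23 °C
Reagents that add atoms: tert-butyldimethylsilyl chloride, CC(C)(C)[Si](C)(C)Cl
Why: Standard silylation that restores C2 symmetry, so that both carbonyl groups of the later diketone see the same α-substituent.

Step 6
Reactants: 7 (1S,4S)-1,4-bis[4-(benzyloxy)-3-methoxyphenyl]-1,4-bis[(tert-butyldimethylsilyl)oxy]but-2-yne
Product: 8 (1S,4S)-1,4-bis[4-(benzyloxy)-3-methoxyphenyl]-1,4-bis[(tert-butyldimethylsilyl)oxy]butane-2,3-dione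
Conditions: KMnO4, NaHCO3, MgSO4, acetone/H2O, 0 → 23 °C
Reagents that add atoms: potassium permanganate, [K+].[O-][Mn](=O)(=O)=O
Why: Permanganate oxidation of an internal alkyne to a 1,2-diketone through a cyclic manganate ester, a known conversion for alkynes flanked by protected carbinols; the buffered, near-neutral medium should keep the benzylic α-protons of 8 from enolising, so both stereocentres are carried through, and silyl and benzyl ethers are not attacked.

Step 7
Reactants: 8 (1S,4S)-1,4-bis[4-(benzyloxy)-3-methoxyphenyl]-1,4-bis[(tert-butyldimethylsilyl)oxy]butane-2,3-dione; 9 trimethylsulfonium iodide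
Product: 11 (2R,2'R)-2,2'-bis{(S)-[4-(benzyloxy)-3-methoxyphenyl][(tert-butyldimethylsilyl)oxy]methyl}-2,2'-bioxirane, via epoxy ketone 10 (not isolated)
Conditions: 9 (3.0 equiv), KN(SiMe3)2 (2.8 equiv), THF, −20 °C; then 8, −78 → −30 °C
Reagents that add atoms: none
Why: Corey–Chaykovsky epoxidation carried out twice in one flask, the closest known reaction type being sulfonium-ylide methylenation of α-silyloxy ketones under non-chelation control. Dimethylsulfonium methylide, formed from 9 and KN(SiMe3)2, adds to one carbonyl carbon of 8 (new C1–C8 bond) and the betaine alkoxide displaces Me2S from the methylene carbon, closing the first oxirane by 3-exo-tet attack to give 10; repetition at the second carbonyl forms C5–C4 and closes the second oxirane in the same 3-exo-tet mode. C1 is set by the adjacent C2 silyloxy centre in the polar Felkin–Anh sense: the C2–OSi bond stands perpendicular to the carbonyl plane and anti to the ylide, which passes the C2 hydrogen while the aryl group lies beside the carbonyl oxygen, so that (S)-C2 gives (R)-C1, and the dipole-opposed Cornforth arrangement leads to the same face. C5 is set in the same way by C6, and in this second addition the oxirane already present at C1 can place its C–O bond anti to the ylide with its small CH2 beside the trajectory, so both flanking centres point to the same face and the C2-symmetric isomer is the matched one. The step needs high facial selectivity at both carbonyls and no enolisation toward the benzylic C2–H and C6–H. The first is secured by the bulky, weakly coordinating TBS ethers and a potassium counter-ion in THF, which leave no chelate to reverse the sense; the second by the high electrophilicity of the 1,2-dicarbonyl, which should capture the ylide at −78 °C faster than it gives up a proton, and by keeping the amide base below the amount of 9 so that no free amide meets 8. Ylide addition is irreversible and ring closure fast, so the kinetic facial preference is what should be isolated.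

Step 8
Reactants: 11 (2R,2'R)-2,2'-bis{(S)-[4-(benzyloxy)-3-methoxyphenyl][(tert-butyldimethylsilyl)oxy]methyl}-2,2'-bioxirane
Product: 14 (1R,2S,5R,6S)-2,6-bis[4-(benzyloxy)-3-methoxyphenyl]-3,7-dioxabicyclo[3.3.0]octane-1,5-diol, via bis-epoxy diol 12 (not isolated), via spiro-epoxy tetrahydrofuranol 13 (not isolated)
Conditions: Bu4NF (2.5 equiv), THF, 0 → 40 °C; aq. NH4Cl
Reagents that add atoms: none
Why: Fluoride desilylation frees the C2 and C6 oxygens as ammonium alkoxides, and each attacks the unsubstituted CH2 of the oxirane on the far bridgehead (O3→C4, then O7→C8) in a 5-exo-tet SN2 opening that touches no stereocentre and turns each oxirane oxygen into a bridgehead hydroxyl. Attack on the near oxirane would require a three- or four-membered ring or SN2 at a quaternary carbon, and the (1R,5R) relationship of 11 permits only the cis-fused bicycle.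

Step 9
Reactants: 14 (1R,2S,5R,6S)-2,6-bis[4-(benzyloxy)-3-methoxyphenyl]-3,7-dioxabicyclo[3.3.0]octane-1,5-diol
Product: 15 (1R,2S,5R,6S)-2,6-bis(4-hydroxy-3-methoxyphenyl)-3,7-dioxabicyclo[3.3.0]octane-1,5-diol
Conditions: H2 (1 atm), 10% Pd/C, EtOAc, 23 °C
Reagents that add atoms: none
Why: Hydrogenolysis of the two aryl benzyl ethers over Pd/C in a neutral aprotic solvent; O-benzyl phenol ethers cleave much faster than the ring benzylic C–O bonds, and the reaction is to be stopped after uptake of two equivalents of hydrogen.

## Compound list

1 | 4-(benzyloxy)-3-methoxybenzaldehyde (O-benzylvanillin) | O=Cc1ccc(OCc2ccccc2)c(OC)c1 | starting material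
2 | trimethylsilylacetylene (ethynyltrimethylsilane) | C#C[Si](C)(C)C | starting material
3 | (S)-1-[4-(benzyloxy)-3-methoxyphenyl]-3-(trimethylsilyl)prop-2-yn-1-ol | COc1cc([C@H](O)C#C[Si](C)(C)C)ccc1OCc1ccccc1 | intermediate
4 | (S)-tert-butyl({1-[4-(benzyloxy)-3-methoxyphenyl]-3-(trimethylsilyl)prop-2-yn-1-yl}oxy)dimethylsilane | COc1cc([C@H](O[Si](C)(C)C(C)(C)C)C#C[Si](C)(C)C)ccc1OCc1ccccc1 | intermediate
5 | (R)-tert-butyl({1-[4-(benzyloxy)-3-methoxyphenyl]prop-2-yn-1-yl}oxy)dimethylsilane (same spatial arrangement as 4) | COc1cc([C@H](O[Si](C)(C)C(C)(C)C)C#C)ccc1OCc1ccccc1 | intermediate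
6 | (1S,4S)-1,4-bis[4-(benzyloxy)-3-methoxyphenyl]-4-[(tert-butyldimethylsilyl)oxy]but-2-yn-1-ol | COc1cc([C@H](O[Si](C)(C)C(C)(C)C)C#C[C@@H](O)c2ccc(OCc3ccccc3)c(OC)c2)ccc1OCc1ccccc1 | intermediate
7 | (1S,4S)-1,4-bis[4-(benzyloxy)-3-methoxyphenyl]-1,4-bis[(tert-butyldimethylsilyl)oxy]but-2-yne | COc1cc([C@H](O[Si](C)(C)C(C)(C)C)C#C[C@@H](O[Si](C)(C)C(C)(C)C)c2ccc(OCc3ccccc3)c(OC)c2)ccc1OCc1ccccc1 | intermediate
8 | (1S,4S)-1,4-bis[4-(benzyloxy)-3-methoxyphenyl]-1,4-bis[(tert-butyldimethylsilyl)oxy]butane-2,3-dione | COc1cc([C@H](O[Si](C)(C)C(C)(C)C)C(=O)C(=O)[C@@H](O[Si](C)(C)C(C)(C)C)c2ccc(OCc3ccccc3)c(OC)c2)ccc1OCc1ccccc1 | intermediate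
9 | trimethylsulfonium iodide | C[S+](C)C.[I-] | starting material
10 | (2S)-2-Ar-2-(TBS-oxy)-1-{(2R)-2-[(S)-Ar(TBS-oxy)methyl]oxiran-2-yl}ethan-1-one (epoxy ketone, not isolated) | COc1cc([C@H](O[Si](C)(C)C(C)(C)C)[C@]2(CO2)C(=O)[C@@H](O[Si](C)(C)C(C)(C)C)c3ccc(OCc4ccccc4)c(OC)c3)ccc1OCc1ccccc1 | intermediate
11 | (2R,2'R)-2,2'-bis{(S)-[4-(benzyloxy)-3-methoxyphenyl][(tert-butyldimethylsilyl)oxy]methyl}-2,2'-bioxirane | COc1cc([C@H](O[Si](C)(C)C(C)(C)C)[C@]2(CO2)[C@@]3(CO3)[C@@H](O[Si](C)(C)C(C)(C)C)c4ccc(OCc5ccccc5)c(OC)c4)ccc1OCc1ccccc1 | intermediate
12 | (2R,2'R)-2,2'-bis{(S)-[4-(benzyloxy)-3-methoxyphenyl](hydroxy)methyl}-2,2'-bioxirane (bis-epoxy diol, not isolated) | COc1cc([C@H](O)[C@]2(CO2)[C@@]3(CO3)[C@@H](O)c4ccc(OCc5ccccc5)c(OC)c4)ccc1OCc1ccccc1 | intermediate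
13 | 4-Ar-7-[(S)-Ar(hydroxy)methyl]-1,5-dioxaspiro[2.4]heptan-7-ol: ring A closed, C5 hydroxyl free, C1 still a spiro-oxirane, C1, C2, C5 and C6 configured as in 14 (not isolated) | COc1cc([C@@H]2OC[C@@](O)([C@@H](O)c3ccc(OCc4ccccc4)c(OC)c3)[C@@]25CO5)ccc1OCc1ccccc1 | intermediate
14 | (1R,2S,5R,6S)-2,6-bis[4-(benzyloxy)-3-methoxyphenyl]-3,7-dioxabicyclo[3.3.0]octane-1,5-diol | COc1cc([C@@H]2OC[C@@]3(O)[C@H](c4ccc(OCc5ccccc5)c(OC)c4)OC[C@@]23O)ccc1OCc1ccccc1 | intermediate
15 | (1R,2S,5R,6S)-2,6-bis(4-hydroxy-3-methoxyphenyl)-3,7-dioxabicyclo[3.3.0]octane-1,5-diol | COc1cc([C@@H]2OC[C@@]3(O)[C@H](c4ccc(O)c(OC)c4)OC[C@@]23O)ccc1O | target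

## Step count and least certain steps

Total: 9 steps. Longest linear sequence: 9 steps (1 → 3 → 4 → 5 → 6 → 7 → 8 → 11 → 14 → 15).

**Step 7 (key step).** The most likely failures are proton transfer from the benzylic α-carbons of 8 to the basic ylide (epimerisation of C2 and C6, or silyl migration in the resulting enolate), incomplete facial selectivity in the second addition, and 1,4-silyl transfer to the betaine oxygen before it closes. The fallback sets out from 7 and abandons the diketone. Ethylene–alkyne metathesis of 7 (ethylene, 1 atm, second-generation Grubbs catalyst RuCl2(=CHPh)(H2IMes)(PCy3), toluene, 80 °C) should give the 2,3-dimethylidene bis(silyl ether) F1. Bu4NF then gives the diene diol F2. Hydroxyl-directed epoxidation with VO(acac)2 and t-BuOOH in CH2Cl2 is known to favour the erythro epoxy alcohol for allylic alcohols that carry a substituent on the inner alkene carbon; this is the same C2/C1 and C6/C5 relationship that the Felkin-type addition is meant to give. The route is rejoined at 12, which is closed to 14 with Bu4NF or catalytic KOt-Bu as in step 8. Here the methylene carbons come from ethylene and the stereocontrol from the free benzylic hydroxyls, and no enolisable ketone is involved.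

**Step 1 (the same reagent system serves step 4).** The risk is insufficient enantiofacial discrimination with a silyl-capped alkyne and an electron-rich aldehyde, and slow alkynyl transfer that lets methyl transfer from Me2Zn compete. In step 4 a shortfall is buffered, because it appears as a separable diastereomer. The fallback sets out from 1. Ethynylmagnesium bromide in THF gives the racemic propargylic alcohol F3. Acylation with Candida antarctica lipase B and vinyl acetate should, by the empirical size rule for secondary alcohols (aryl large, ethynyl medium), acylate the needed enantiomer to the (R)-acetate F4 and leave the other enantiomer of F3 behind. K2CO3 in MeOH gives the (R)-alcohol F5, and TBSCl/imidazole returns to the route at 5.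

**Step 6.** The risks are oxidation beyond the dione (C–C cleavage to arylacetic acid derivatives), attack of permanganate on the electron-rich rings or the benzylic C–H bonds, a sluggish reaction at the hindered alkyne, and epimerisation of 8 during isolation. The fallback sets out from 7. Semi-hydrogenation (H2, Pd/CaCO3 poisoned with Pb(OAc)2, quinoline) gives the (Z)-alkene F6. OsO4 (catalytic) with N-methylmorpholine N-oxide gives the diol F7 as a single isomer, since the two alkene faces are related by the C2 axis. Dess–Martin periodinane buffered with NaHCO3 oxidises both carbinols without base and returns to the route at 8.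

**Step 8.** The alkoxide may stray to other electrophilic sites (Payne-type transposition onto the near oxirane, oxetane formation), the sequence may stall at 13 because the second closure has to build the strained cis-bicycle, and silyl transfer to the tertiary alkoxide may occur. The fallback sets out from 11 and inverts the polarity of the ring-closing bonds. KOH in aqueous DMSO at 70 °C opens both oxiranes at CH2 with hydroxide while the silyl ethers stay on, giving the bis(silyl) tetraol F8. Bu4NF gives the hexaol F9. Camphorsulfonic acid in MeCN then ionises the p-alkoxybenzylic carbinols, and the primary hydroxyls capture the cations (O3–C2 and O7–C6 formed instead of O3–C4 and O7–C8) under thermodynamic control, which favours the exo-aryl isomer with C1 and C5 untouched. The route is rejoined at 14.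

**Step 9.** The risk is hydrogenolysis running on into the ring C2–O3 and C6–O7 bonds, which are p-oxygenated benzylic ethers, once or while the benzyl groups leave. The fallback sets out from 11 and changes the order of events. Hydrogenolysis of 11 (H2, Pd/C, EtOAc) is carried out before any ring benzylic ether exists and gives the bis-phenol bis(silyl ether) F10. Bu4NF then removes the silyl groups and drives the same double 5-exo closure, arriving directly at 15.

## Further compounds

F1 | step 7 | (1S,4S)-1,4-bis[4-(benzyloxy)-3-methoxyphenyl]-1,4-bis[(tert-butyldimethylsilyl)oxy]-2,3-dimethylidenebutane | COc1cc([C@H](O[Si](C)(C)C(C)(C)C)C(=C)C(=C)[C@@H](O[Si](C)(C)C(C)(C)C)c2ccc(OCc3ccccc3)c(OC)c2)ccc1OCc1ccccc1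
F2 | step 7 | (1S,4S)-1,4-bis[4-(benzyloxy)-3-methoxyphenyl]-2,3-dimethylidenebutane-1,4-diol | COc1cc([C@H](O)C(=C)C(=C)[C@@H](O)c2ccc(OCc3ccccc3)c(OC)c2)ccc1OCc1ccccc1
F3 | step 1 | racemic 1-[4-(benzyloxy)-3-methoxyphenyl]prop-2-yn-1-ol | COc1cc(C(O)C#C)ccc1OCc1ccccc1
F4 | step 1 | (R)-1-[4-(benzyloxy)-3-methoxyphenyl]prop-2-yn-1-yl acetate | COc1cc([C@H](OC(C)=O)C#C)ccc1OCc1ccccc1
F5 | step 1 | (R)-1-[4-(benzyloxy)-3-methoxyphenyl]prop-2-yn-1-ol | COc1cc([C@H](O)C#C)ccc1OCc1ccccc1
F6 | step 6 | (Z)-1,4-bis[4-(benzyloxy)-3-methoxyphenyl]-1,4-bis[(tert-butyldimethylsilyl)oxy]but-2-ene, benzylic centres as in 7 [(1R,4R) by the sequence rule, alkenyl ranking below aryl] | COc1cc([C@H](O[Si](C)(C)C(C)(C)C)/C=C\[C@@H](O[Si](C)(C)C(C)(C)C)c2ccc(OCc3ccccc3)c(OC)c2)ccc1OCc1ccccc1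
F7 | step 6 | (1S,2R,3S,4S)-1,4-bis[4-(benzyloxy)-3-methoxyphenyl]-1,4-bis[(tert-butyldimethylsilyl)oxy]butane-2,3-diol | COc1cc([C@H](O[Si](C)(C)C(C)(C)C)[C@H](O)[C@H](O)[C@@H](O[Si](C)(C)C(C)(C)C)c2ccc(OCc3ccccc3)c(OC)c2)ccc1OCc1ccccc1
F8 | step 8 | (1S,2R,3R,4S)-1,4-bis[4-(benzyloxy)-3-methoxyphenyl]-1,4-bis[(tert-butyldimethylsilyl)oxy]-2,3-bis(hydroxymethyl)butane-2,3-diol | COc1cc([C@H](O[Si](C)(C)C(C)(C)C)[C@](O)(CO)[C@@](O)(CO)[C@@H](O[Si](C)(C)C(C)(C)C)c2ccc(OCc3ccccc3)c(OC)c2)ccc1OCc1ccccc1
F9 | step 8 | (1S,2R,3R,4S)-1,4-bis[4-(benzyloxy)-3-methoxyphenyl]-2,3-bis(hydroxymethyl)butane-1,2,3,4-tetraol | COc1cc([C@H](O)[C@](O)(CO)[C@@](O)(CO)[C@@H](O)c2ccc(OCc3ccccc3)c(OC)c2)ccc1OCc1ccccc1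
F10 | step 9 | (2R,2'R)-2,2'-bis{(S)-(4-hydroxy-3-methoxyphenyl)[(tert-butyldimethylsilyl)oxy]methyl}-2,2'-bioxirane | COc1cc([C@H](O[Si](C)(C)C(C)(C)C)[C@]2(CO2)[C@@]3(CO3)[C@@H](O[Si](C)(C)C(C)(C)C)c4ccc(O)c(OC)c4)ccc1O
A1 | alternative 1 | 2,6-di-O-acetyl-1,5-O-isopropylidene-3,7-dioxabicyclo[3.3.0]octane-1,2,5,6-tetraol (bis-lactol diacetate, anomeric mixture) | CC(=O)OC1OC[C@@]2(OC(C)(C)O3)C(OC(C)=O)OC[C@@]123
A2 | alternative 1 | [4-(benzyloxy)-3-methoxyphenyl]zinc bromide | COc1cc([Zn]Br)ccc1OCc1ccccc1
A3 | alternative 1 | 1,5-O-isopropylidene derivative of 14 | COc1cc([C@@H]2OC[C@@]3(OC(C)(C)O4)[C@H](c5ccc(OCc6ccccc6)c(OC)c5)OC[C@@]234)ccc1OCc1ccccc1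
A4 | alternative 2 | 5-[4-(benzyloxy)-3-methoxyphenyl]-4-hydroxy-4-({[4-(benzyloxy)-3-methoxyphenyl]methoxy}methyl)oxolane-2,3-dione, configured at C5 and C6 as in 15 | COc1cc(COC[C@@]2(O)[C@H](c3ccc(OCc4ccccc4)c(OC)c3)OC(=O)C2=O)ccc1OCc1ccccc1
A5 | alternative 2 | 1,5-dihydroxy-2,6-bis[4-(benzyloxy)-3-methoxyphenyl]-3,7-dioxabicyclo[3.3.0]octan-8-one | COc1cc([C@@H]2OC[C@@]3(O)[C@H](c4ccc(OCc5ccccc5)c(OC)c4)OC(=O)[C@@]23O)ccc1OCc1ccccc1
A6 | alternative 3 | dimethyl (4R,5R)-2,2-dimethyl-1,3-dioxolane-4,5-dicarboxylate (dimethyl L-tartrate acetonide) | COC(=O)[C@@H]1OC(C)(C)O[C@H]1C(=O)OC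
A7 | alternative 3 | 1,5-O-isopropylidene-2,6-bis[4-(benzyloxy)-3-methoxyphenyl]-1,5-dihydroxy-3,7-dioxabicyclo[3.3.0]octane-4,8-dione | COc1cc([C@@H]2OC(=O)[C@@]3(OC(C)(C)O4)[C@H](c5ccc(OCc6ccccc6)c(OC)c5)OC(=O)[C@@]234)ccc1OCc1ccccc1
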